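**Retrosynthetic overview**
1. 21 ⇐ 20: one hydrogenolysis removes four benzyl ethers.
2. Lactone ring (closed last): 20 ⇐ 18 by reductive removal of the oxazolidinone, 5-exo lactonization onto the tert-butyl ester and base equilibration to trans. 18 ⇐ 13 + 17 by oxidative enolate heterocoupling, which makes the 8–8' bond.
3. Dihydrobenzofuran ring (closed first): 13 ⇐ 11 ⇐ 4 + 9 by oxidative phenoxy-radical 8–5' cross-coupling and trapping of the quinone methide by the ring B phenol. A camphorsultam on the feruloyl partner sets C2/C3, and a benzyl ether on O3 of the catechol unit steers the coupling to C5.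
4. 4, 9 and 17 come in one or two steps from commercial 1 + 2, 5 + 6 and 14 + 15.

The enantiomer of bornane-10,2-sultam is chosen so that it steers the 8–5' coupling to the (2S,3S) adduct 11; I could not derive the sense with certainty, so it must be determined on the first run.

**Step 1**
Reactants: 1 3-(benzyloxy)-4-hydroxybenzaldehyde; 2 tert-butyl (triphenylphosphoranylidene)acetate
Product: 3 tert-butyl (E)-3-[3-(benzyloxy)-4-hydroxyphenyl]prop-2-enoate
Conditions: PhMe, 90 °C, 6 h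
Reagents that add atoms: none
Why: Wittig olefination with a stabilized ylide tolerates the free phenol and gives the E-cinnamate, with no stereocentre formed.

**Step 2**
Reactants: 3 tert-butyl (E)-3-[3-(benzyloxy)-4-hydroxyphenyl]prop-2-enoate
Product: 4 tert-butyl 3-[3-(benzyloxy)-4-hydroxyphenyl]propanoate
Conditions: H2 (4 atm), RhCl(PPh3)3 (3 mol %), PhMe/EtOH 1:1, 50 °C
Reagents that add atoms: none
Why: Homogeneous catalytic hydrogenation with Wilkinson's catalyst saturates the cinnamate C=C and cannot hydrogenolyse the aryl benzyl ether.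

**Step 3**
Reactants: 5 (E)-3-(4-acetoxy-3-methoxyphenyl)prop-2-enoic acid (O-acetylferulic acid); 6 bornane-10,2-sultam (the enantiomer that gives 11 in step 4)
Product: 9 N-[(E)-feruloyl]bornane-10,2-sultam, via acid chloride 7 (not isolated), via O-acetyl amide 8 (not isolated)
Conditions: (COCl)2, cat. DMF, CH2Cl2, 0 °C → rt, evaporate; 6, NaH, PhMe, 0 °C → rt; then pyrrolidine (1.5 equiv), 0 °C, 30 min
Reagents that add atoms: none
Why: N-acylation of the sodium salt of Oppolzer's sultam by the acid chloride, then selective aminolysis of the far more electrophilic aryl acetate in the same flask, gives the free-phenol enoyl sultam with the E alkene intact.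

**Step 4**
Reactants: 4 tert-butyl 3-[3-(benzyloxy)-4-hydroxyphenyl]propanoate; 9 N-[(E)-feruloyl]bornane-10,2-sultam
Product: 11 tert-butyl 3-{(2S,3S)-7-(benzyloxy)-2-(4-hydroxy-3-methoxyphenyl)-3-[(bornane-10,2-sultam-N-yl)carbonyl]-2,3-dihydro-1-benzofuran-5-yl}propanoate, via quinone methide 10 (not isolated)
Conditions: Ag2O (1.3 equiv), 4 (3 equiv, excess recovered), 9 added over 10 h by syringe pump, CH2Cl2/acetone 4:1, rt, dark; chromatography removes the minor trans diastereomer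
Reagents that add atoms: none
Why: Proposed new method: Ag2O oxidises both phenols by one electron, the ferulamide radical (spin at C8) and the radical of 4 (spin at C5, ortho to oxygen; O3 is a benzyl ether, so no benzodioxane can form) couple 8–5' as in the biosynthetic phenoxy-radical coupling, ring B re-aromatises to quinone methide 10 and its phenol adds to C7 anti to the acyl group to close the trans-dihydrobenzofuran, while the sultam shields one face of C8 so that C3 and with it C2 are set in this one step; the closest known reactions are the Ag2O homodimerisation of this same sultam amide (about 80% de, trans only) and Ag2O cross-couplings of ferulates or coniferyl alcohol with saturated guaiacyl phenols.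

**Step 5**
Reactants: 11 tert-butyl 3-{(2S,3S)-7-(benzyloxy)-2-(4-hydroxy-3-methoxyphenyl)-3-[(bornane-10,2-sultam-N-yl)carbonyl]-2,3-dihydro-1-benzofuran-5-yl}propanoate
Product: 12 tert-butyl 3-[(2S,3R)-7-(benzyloxy)-2-(4-hydroxy-3-methoxyphenyl)-3-(hydroxymethyl)-2,3-dihydro-1-benzofuran-5-yl]propanoate
Conditions: LiBH4 (3 equiv), THF/MeOH 20:1, 0 °C, 2 h; aq. NH4Cl
Reagents that add atoms: none
Why: Hydride reduction cleaves the activated N-acyl sultam to the primary alcohol and returns the auxiliary while the tert-butyl ester is inert to LiBH4; C3 keeps its spatial arrangement and only its descriptor changes from S to R.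

**Step 6**
Reactants: 12 tert-butyl 3-[(2S,3R)-7-(benzyloxy)-2-(4-hydroxy-3-methoxyphenyl)-3-(hydroxymethyl)-2,3-dihydro-1-benzofuran-5-yl]propanoate
Product: 13 tert-butyl 3-{(2S,3R)-7-(benzyloxy)-2-[4-(benzyloxy)-3-methoxyphenyl]-3-[(benzyloxy)methyl]-2,3-dihydro-1-benzofuran-5-yl}propanoate
Conditions: NaH (2.4 equiv), BnBr (2.4 equiv), Bu4NI (cat.), DMF, 0 °C → rt
Reagents that add atoms: benzyl bromide, BrCc1ccccc1
Why: Williamson etherification of the phenoxide and the primary alkoxide masks both acidic hydroxyls for the enolate chemistry, and NaH does not enolise the tert-butyl ester.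

**Step 7**
Reactants: 14 3-[4-(benzyloxy)-3-methoxyphenyl]propanoic acid; 15 (R)-4-benzyl-1,3-oxazolidin-2-one
Product: 17 (R)-4-benzyl-3-{3-[4-(benzyloxy)-3-methoxyphenyl]propanoyl}-1,3-oxazolidin-2-one, via mixed pivalic anhydride 16 (not isolated)
Conditions: t-BuCOCl, Et3N, THF, −20 °C; then 15, LiCl, −20 °C → rt
Reagents that add atoms: none
Why: Mixed-anhydride N-acylation of the Evans oxazolidinone, in which LiCl activates the auxiliary and attack goes to the unhindered carbonyl of the anhydride.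

**Step 8**
Reactants: 13 tert-butyl 3-{(2S,3R)-7-(benzyloxy)-2-[4-(benzyloxy)-3-methoxyphenyl]-3-[(benzyloxy)methyl]-2,3-dihydro-1-benzofuran-5-yl}propanoate; 17 (R)-4-benzyl-3-{3-[4-(benzyloxy)-3-methoxyphenyl]propanoyl}-1,3-oxazolidin-2-one
Product: 18 tert-butyl (2RS,3S)-4-[(4R)-4-benzyl-2-oxo-1,3-oxazolidin-3-yl]-3-[4-(benzyloxy)-3-methoxybenzyl]-2-({(2S,3R)-7-(benzyloxy)-2-[4-(benzyloxy)-3-methoxyphenyl]-3-[(benzyloxy)methyl]-2,3-dihydro-1-benzofuran-5-yl}methyl)-4-oxobutanoate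
Conditions: 17 (1.5 equiv) and 13 in THF added to LiN(iPr)2 (2.6 equiv), −78 °C, 30 min; Fe(acac)3 (2.6 equiv), −78 °C → rt
Reagents that add atoms: none
Why: Oxidative enolate heterocoupling, in which Fe(acac)3 oxidises the mixed lithium enolates and the new 8–8' bond forms anti to the benzyl group of the chelated Z-imide enolate (same sense as Evans alkylation), fixing the future lactone C4 as S, while the ester-side centre forms as an epimer mixture that step 9 corrects.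

**Step 9**
Reactants: 18 tert-butyl (2RS,3S)-4-[(4R)-4-benzyl-2-oxo-1,3-oxazolidin-3-yl]-3-[4-(benzyloxy)-3-methoxybenzyl]-2-({(2S,3R)-7-(benzyloxy)-2-[4-(benzyloxy)-3-methoxyphenyl]-3-[(benzyloxy)methyl]-2,3-dihydro-1-benzofuran-5-yl}methyl)-4-oxobutanoate
Product: 20 (3S,4S)-4-[4-(benzyloxy)-3-methoxybenzyl]-3-({(2S,3R)-7-(benzyloxy)-2-[4-(benzyloxy)-3-methoxyphenyl]-3-[(benzyloxy)methyl]-2,3-dihydro-1-benzofuran-5-yl}methyl)oxolan-2-one, via hydroxy ester 19 (not isolated)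
Conditions: LiBH4 (2 equiv), MeOH (2 equiv), THF, 0 °C; aq. NH4Cl, extract; crude 19 in THF, KOtBu (1.5 equiv), 0 °C → rt, 2 h
Reagents that add atoms: none
Why: Hydride reduction cleaves the imide to the primary alcohol without touching the tert-butyl ester, and tert-butoxide then drives 5-exo lactonization and equilibrates the enolisable C3 to the thermodynamically preferred trans (3S,4S) lactone, C4 being fixed.

**Step 10**
Reactants: 20 (3S,4S)-4-[4-(benzyloxy)-3-methoxybenzyl]-3-({(2S,3R)-7-(benzyloxy)-2-[4-(benzyloxy)-3-methoxyphenyl]-3-[(benzyloxy)methyl]-2,3-dihydro-1-benzofuran-5-yl}methyl)oxolan-2-one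
Product: 21 (3S,4S)-3-{[(2S,3R)-7-hydroxy-2-(4-hydroxy-3-methoxyphenyl)-3-(hydroxymethyl)-2,3-dihydro-1-benzofuran-5-yl]methyl}-4-(4-hydroxy-3-methoxybenzyl)oxolan-2-one
Conditions: H2 (1 atm), Pd(OH)2/C, EtOAc/EtOH 2:1, rt, monitored and stopped at full conversion
Reagents that add atoms: none
Why: Catalytic hydrogenolysis cleaves the three aryl benzyl ethers and the primary alkyl benzyl ether under neutral conditions that leave the lactone, the cyclic benzylic aryl ether and all four stereocentres untouched.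

**Compound list**
1 | 3-(benzyloxy)-4-hydroxybenzaldehyde | O=Cc1ccc(O)c(OCc2ccccc2)c1 | starting material
2 | tert-butyl (triphenylphosphoranylidene)acetate | CC(C)(C)OC(=O)C=P(c1ccccc1)(c1ccccc1)c1ccccc1 | starting material
3 | tert-butyl (E)-3-[3-(benzyloxy)-4-hydroxyphenyl]prop-2-enoate | CC(C)(C)OC(=O)/C=C/c1ccc(O)c(OCc2ccccc2)c1 | intermediate
4 | tert-butyl 3-[3-(benzyloxy)-4-hydroxyphenyl]propanoate | CC(C)(C)OC(=O)CCc1ccc(O)c(OCc2ccccc2)c1 | intermediate
5 | (E)-3-(4-acetoxy-3-methoxyphenyl)prop-2-enoic acid | COc1cc(/C=C/C(=O)O)ccc1OC(C)=O | starting material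
6 | bornane-10,2-sultam (one enantiomer; sultam stereochemistry not shown here or in 8–11) | CC1(C)C2CCC13CS(=O)(=O)NC3C2 | starting material
7 | (E)-3-(4-acetoxy-3-methoxyphenyl)prop-2-enoyl chloride | COc1cc(/C=C/C(=O)Cl)ccc1OC(C)=O | intermediate
8 | N-[(E)-3-(4-acetoxy-3-methoxyphenyl)prop-2-enoyl]bornane-10,2-sultam | CC1(C)C2CCC13CS(=O)(=O)N(C(=O)/C=C/c4ccc(OC(C)=O)c(OC)c4)C3C2 | intermediate
9 | N-[(E)-feruloyl]bornane-10,2-sultam | CC1(C)C2CCC13CS(=O)(=O)N(C(=O)/C=C/c4ccc(O)c(OC)c4)C3C2 | intermediate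
10 | 8–5'-coupled p-quinone methide (ring B re-aromatised, C8 set) | CC1(C)C2CCC13CS(=O)(=O)N(C(=O)[C@@H](c4cc(CCC(=O)OC(C)(C)C)cc(OCc5ccccc5)c4O)C=C4C=CC(=O)C(OC)=C4)C3C2 | intermediate
11 | tert-butyl 3-{(2S,3S)-7-(benzyloxy)-2-(4-hydroxy-3-methoxyphenyl)-3-[(bornane-10,2-sultam-N-yl)carbonyl]-2,3-dihydro-1-benzofuran-5-yl}propanoate | CC1(C)C2CCC13CS(=O)(=O)N(C(=O)[C@@H]4[C@@H](c5ccc(O)c(OC)c5)Oc5c(OCc6ccccc6)cc(CCC(=O)OC(C)(C)C)cc45)C3C2 | intermediate
12 | tert-butyl 3-[(2S,3R)-7-(benzyloxy)-2-(4-hydroxy-3-methoxyphenyl)-3-(hydroxymethyl)-2,3-dihydro-1-benzofuran-5-yl]propanoate | CC(C)(C)OC(=O)CCc1cc(OCc2ccccc2)c2c(c1)[C@H](CO)[C@@H](c1ccc(O)c(OC)c1)O2 | intermediate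
13 | tert-butyl 3-{(2S,3R)-7-(benzyloxy)-2-[4-(benzyloxy)-3-methoxyphenyl]-3-[(benzyloxy)methyl]-2,3-dihydro-1-benzofuran-5-yl}propanoate | CC(C)(C)OC(=O)CCc1cc(OCc2ccccc2)c2c(c1)[C@H](COCc1ccccc1)[C@@H](c1ccc(OCc3ccccc3)c(OC)c1)O2 | intermediate
14 | 3-[4-(benzyloxy)-3-methoxyphenyl]propanoic acid | COc1cc(CCC(=O)O)ccc1OCc1ccccc1 | starting material
15 | (R)-4-benzyl-1,3-oxazolidin-2-one | O=C1N[C@H](Cc2ccccc2)CO1 | starting material
16 | 3-[4-(benzyloxy)-3-methoxyphenyl]propanoic pivalic anhydride | COc1cc(CCC(=O)OC(=O)C(C)(C)C)ccc1OCc1ccccc1 | intermediate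
17 | (R)-4-benzyl-3-{3-[4-(benzyloxy)-3-methoxyphenyl]propanoyl}-1,3-oxazolidin-2-one | COc1cc(CCC(=O)N2[C@H](Cc3ccccc3)COC2=O)ccc1OCc1ccccc1 | intermediate
18 | tert-butyl (2RS,3S)-4-[(4R)-4-benzyl-2-oxo-1,3-oxazolidin-3-yl]-3-[4-(benzyloxy)-3-methoxybenzyl]-2-({(2S,3R)-7-(benzyloxy)-2-[4-(benzyloxy)-3-methoxyphenyl]-3-[(benzyloxy)methyl]-2,3-dihydro-1-benzofuran-5-yl}methyl)-4-oxobutanoate | CC(C)(C)OC(=O)C(Cc1cc(OCc2ccccc2)c2c(c1)[C@H](COCc1ccccc1)[C@@H](c1ccc(OCc3ccccc3)c(OC)c1)O2)[C@H](Cc1ccc(OCc2ccccc2)c(OC)c1)C(=O)N1[C@H](Cc2ccccc2)COC1=O | intermediate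
19 | tert-butyl (2RS,3S)-3-[4-(benzyloxy)-3-methoxybenzyl]-2-({(2S,3R)-7-(benzyloxy)-2-[4-(benzyloxy)-3-methoxyphenyl]-3-[(benzyloxy)methyl]-2,3-dihydro-1-benzofuran-5-yl}methyl)-4-hydroxybutanoate | CC(C)(C)OC(=O)C(Cc1cc(OCc2ccccc2)c2c(c1)[C@H](COCc1ccccc1)[C@@H](c1ccc(OCc3ccccc3)c(OC)c1)O2)[C@H](Cc1ccc(OCc2ccccc2)c(OC)c1)CO | intermediate
20 | (3S,4S)-4-[4-(benzyloxy)-3-methoxybenzyl]-3-({(2S,3R)-7-(benzyloxy)-2-[4-(benzyloxy)-3-methoxyphenyl]-3-[(benzyloxy)methyl]-2,3-dihydro-1-benzofuran-5-yl}methyl)oxolan-2-one | COc1cc(C[C@@H]2COC(=O)[C@H]2Cc2cc(OCc3ccccc3)c3c(c2)[C@H](COCc2ccccc2)[C@@H](c2ccc(OCc4ccccc4)c(OC)c2)O3)ccc1OCc1ccccc1 | intermediate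
21 | (3S,4S)-3-{[(2S,3R)-7-hydroxy-2-(4-hydroxy-3-methoxyphenyl)-3-(hydroxymethyl)-2,3-dihydro-1-benzofuran-5-yl]methyl}-4-(4-hydroxy-3-methoxybenzyl)oxolan-2-one | COc1cc(C[C@@H]2COC(=O)[C@H]2Cc2cc(O)c3c(c2)[C@H](CO)[C@@H](c2ccc(O)c(OC)c2)O3)ccc1O | target

**Step count**
Total: 10 steps. Longest linear sequence: 8 steps (1, 2, 4, 5, 6, 8, 9, 10); steps 3 and 7 are side branches.

**Three steps most likely to fail, each with a fallback**

Step 4 (cross-coupling yield, 8–O–4 and homodimer by-products, unproven level of induction). The fallback sets out from 4 and comes back at 12. Phenol 4 (3 equiv) is coupled with commercial (E)-coniferyl alcohol under Ag2O in CH2Cl2/acetone, which gives the racemic trans diol F1 directly and makes steps 3 and 5 unnecessary. The racemate is then resolved by preparative chromatography on a cellulose tris(3,5-dimethylphenylcarbamate) phase; the (2S,3R) enantiomer is 12 and the route continues at step 6. Stereocontrol is thus replaced by resolution.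

Step 8 (heterocoupling of a large, precious ester; homodimers; facial control at the imide carbon). The fallback sets out from 13 and comes back at 18 by a two-electron alkylation instead of a radical coupling. Ester 13 is deprotonated with LiN(iPr)2 and hydroxylated with 2-(phenylsulfonyl)-3-phenyloxaziridine to the α-hydroxy ester F2, which Tf2O/2,6-lutidine converts into the α-triflyloxy ester F3. The sodium enolate of 17 (NaN(SiMe3)2, THF, −78 °C, used in excess) displaces the triflate in an SN2 alkylation anti to the auxiliary benzyl group and gives 18, again as a C2 epimer mixture that step 9 corrects.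

Step 10 (the primary alkyl benzyl ether is slow to cleave, and long exposure risks hydrogenolysis of the benzylic C2–O bond of the dihydrobenzofuran). The fallback sets out from 12 and comes back at 21 with a different protecting group on the alcohol. The phenol alone is benzylated (BnBr, K2CO3, acetone) to the phenol benzyl ether F4, and the alcohol is silylated (TBSCl, imidazole, DMF) to the silyl ether F5. Heterocoupling with 17 as in step 8 gives the succinate F6; LiBH4 then KOtBu as in step 9 give, by way of the hydroxy ester F7, the silylated lactone F8. Bu4NF/AcOH in THF frees the alcohol F9, and a brief hydrogenolysis (Pd/C, H2, 1 atm, under 1 h) of only three aryl benzyl ethers gives 21.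

**Further compounds**
F1 | step 4 | racemic trans tert-butyl 3-[7-(benzyloxy)-2-(4-hydroxy-3-methoxyphenyl)-3-(hydroxymethyl)-2,3-dihydro-1-benzofuran-5-yl]propanoate | CC(C)(C)OC(=O)CCc1cc(OCc2ccccc2)c2c(c1)[C@H](CO)[C@@H](c1ccc(O)c(OC)c1)O2.CC(C)(C)OC(=O)CCc1cc(OCc2ccccc2)c2c(c1)[C@@H](CO)[C@H](c1ccc(O)c(OC)c1)O2
F2 | step 8 | tert-butyl (2RS)-3-{(2S,3R)-7-(benzyloxy)-2-[4-(benzyloxy)-3-methoxyphenyl]-3-[(benzyloxy)methyl]-2,3-dihydro-1-benzofuran-5-yl}-2-hydroxypropanoate | CC(C)(C)OC(=O)C(O)Cc1cc(OCc2ccccc2)c2c(c1)[C@H](COCc1ccccc1)[C@@H](c1ccc(OCc3ccccc3)c(OC)c1)O2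
F3 | step 8 | tert-butyl (2RS)-3-{(2S,3R)-7-(benzyloxy)-2-[4-(benzyloxy)-3-methoxyphenyl]-3-[(benzyloxy)methyl]-2,3-dihydro-1-benzofuran-5-yl}-2-[(trifluoromethanesulfonyl)oxy]propanoate | CC(C)(C)OC(=O)C(OS(=O)(=O)C(F)(F)F)Cc1cc(OCc2ccccc2)c2c(c1)[C@H](COCc1ccccc1)[C@@H](c1ccc(OCc3ccccc3)c(OC)c1)O2
F4 | step 10 | tert-butyl 3-{(2S,3R)-7-(benzyloxy)-2-[4-(benzyloxy)-3-methoxyphenyl]-3-(hydroxymethyl)-2,3-dihydro-1-benzofuran-5-yl}propanoate | CC(C)(C)OC(=O)CCc1cc(OCc2ccccc2)c2c(c1)[C@H](CO)[C@@H](c1ccc(OCc3ccccc3)c(OC)c1)O2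
F5 | step 10 | tert-butyl 3-{(2S,3R)-7-(benzyloxy)-2-[4-(benzyloxy)-3-methoxyphenyl]-3-{[(tert-butyldimethylsilyl)oxy]methyl}-2,3-dihydro-1-benzofuran-5-yl}propanoate | CC(C)(C)OC(=O)CCc1cc(OCc2ccccc2)c2c(c1)[C@H](CO[Si](C)(C)C(C)(C)C)[C@@H](c1ccc(OCc3ccccc3)c(OC)c1)O2
F6 | step 10 | tert-butyl (2RS,3S)-4-[(4R)-4-benzyl-2-oxo-1,3-oxazolidin-3-yl]-3-[4-(benzyloxy)-3-methoxybenzyl]-2-({(2S,3R)-7-(benzyloxy)-2-[4-(benzyloxy)-3-methoxyphenyl]-3-{[(tert-butyldimethylsilyl)oxy]methyl}-2,3-dihydro-1-benzofuran-5-yl}methyl)-4-oxobutanoate | CC(C)(C)OC(=O)C(Cc1cc(OCc2ccccc2)c2c(c1)[C@H](CO[Si](C)(C)C(C)(C)C)[C@@H](c1ccc(OCc3ccccc3)c(OC)c1)O2)[C@H](Cc1ccc(OCc2ccccc2)c(OC)c1)C(=O)N1[C@H](Cc2ccccc2)COC1=O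
F7 | step 10 | tert-butyl (2RS,3S)-3-[4-(benzyloxy)-3-methoxybenzyl]-2-({(2S,3R)-7-(benzyloxy)-2-[4-(benzyloxy)-3-methoxyphenyl]-3-{[(tert-butyldimethylsilyl)oxy]methyl}-2,3-dihydro-1-benzofuran-5-yl}methyl)-4-hydroxybutanoate | CC(C)(C)OC(=O)C(Cc1cc(OCc2ccccc2)c2c(c1)[C@H](CO[Si](C)(C)C(C)(C)C)[C@@H](c1ccc(OCc3ccccc3)c(OC)c1)O2)[C@H](Cc1ccc(OCc2ccccc2)c(OC)c1)CO
F8 | step 10 | (3S,4S)-4-[4-(benzyloxy)-3-methoxybenzyl]-3-({(2S,3R)-7-(benzyloxy)-2-[4-(benzyloxy)-3-methoxyphenyl]-3-{[(tert-butyldimethylsilyl)oxy]methyl}-2,3-dihydro-1-benzofuran-5-yl}methyl)oxolan-2-one | COc1cc(C[C@@H]2COC(=O)[C@H]2Cc2cc(OCc3ccccc3)c3c(c2)[C@H](CO[Si](C)(C)C(C)(C)C)[C@@H](c2ccc(OCc4ccccc4)c(OC)c2)O3)ccc1OCc1ccccc1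
F9 | step 10 | (3S,4S)-4-[4-(benzyloxy)-3-methoxybenzyl]-3-({(2S,3R)-7-(benzyloxy)-2-[4-(benzyloxy)-3-methoxyphenyl]-3-(hydroxymethyl)-2,3-dihydro-1-benzofuran-5-yl}methyl)oxolan-2-one | COc1cc(C[C@@H]2COC(=O)[C@H]2Cc2cc(OCc3ccccc3)c3c(c2)[C@H](CO)[C@@H](c2ccc(OCc4ccccc4)c(OC)c2)O3)ccc1OCc1ccccc1
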